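**Strategy.** The cyclohexanol is divided into two three-carbon units: C6–C1–C2 (ring CH2, carbinol carbon, chain-bearing CH) and C3–C4–C5 (CMe2 and two CH2). In one flask the α,α′-dianion of 3-methylbutan-2-one is alkylated by the primary triflate of a Sharpless-derived (2S,3S)-epoxy alcohol (C5–C6 bond), and the enolate thus unveiled opens the epoxide at its secondary carbon (C2–C3 bond). The step exploits the trans C1-hydroxyl/C2-side-chain pair of the ring, which is the anti-opened E-epoxide of an acyclic C25 polyene allylic alcohol made from geranyl and farnesyl bromides. The temporary ring ketone at C4 is removed by Wolff–Kishner reduction.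

Key step: step 6

Remark: bromides 1 and 4 are taken as the commercial (E)- and (2E,6E)-isomers and ketone 8 as commercial; the locants C1–C6 used above are those of the target cyclohexanol.

Step 1
Reactants: 1 (E)-geranyl bromide
Product: 2 geranyl phenyl sulfone
Conditions: PhSO2Na, DMF, 25 °C
Reagents that add atoms: sodium benzenesulfinate, [Na+].[O-]S(=O)c1ccccc1
Why: SN2 S-alkylation of the sulfinate at the primary allylic carbon (sulfinate alkylation) should give the allylic sulfone with the E-alkene unchanged; no stereocentre is formed.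

Step 2
Reactants: 2 geranyl phenyl sulfone
Product: 3 (2E,6E)-2,6-dimethyl-8-(phenylsulfonyl)octa-2,6-dien-1-ol
Conditions: SeO2 (cat.), t-BuOOH, CH2Cl2, 25 °C
Reagents that add atoms: selenium dioxide, O=[Se]=O (catalytic oxygen-transfer agent); tert-butyl hydroperoxide, CC(C)(C)OO (terminal oxidant)
Why: Catalytic SeO2 allylic oxidation (Riley oxidation: ene reaction, then [2,3]-sigmatropic shift) should hydroxylate the E-methyl group of the terminal, more electron-rich alkene, the alkene next to the sulfonyl group being deactivated; the new alkene is E and no stereocentre is formed.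

Step 3
Reactants: 3 (2E,6E)-2,6-dimethyl-8-(phenylsulfonyl)octa-2,6-dien-1-ol; 4 (2E,6E)-farnesyl bromide
Product: 5 (2E,6E,10E,14E)-2,6,11,15,19-pentamethyl-8-(phenylsulfonyl)icosa-2,6,10,14,18-pentaen-1-ol (racemic at C8)
Conditions: n-BuLi (2.1 equiv), THF–DMPU, −78 °C; then 4, −78 → −20 °C
Reagents that add atoms: none
Why: The α-sulfonyl carbanion of the alkoxide–carbanion dianion should displace the allylic bromide at carbon (Julia-type allylic sulfone alkylation), joining the two halves tail to tail with all E-alkenes retained; the sulfone-bearing carbon is a racemic centre that is erased in step 4.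

Step 4
Reactants: 5 the C25 hydroxy sulfone
Product: 6 (2E,6E,10E,14E)-2,6,11,15,19-pentamethylicosa-2,6,10,14,18-pentaen-1-ol
Conditions: PdCl2(dppp) (5 mol %), LiBHEt3 (3 equiv), THF, 0 °C
Reagents that add atoms: none
Why: Zerovalent palladium should ionise the allylic sulfone and hydride from LiBHEt3 should attack the less substituted terminus of the π-allyl complex (palladium-catalysed reductive desulfonylation), so the trisubstituted E-alkene stays in place; the first equivalent of hydride only deprotonates the alcohol.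

Step 5
Reactants: 6 the C25 allylic alcohol
Product: 7 [(2S,3S)-2-methyl-3-[(3E,7E,11E)-3,8,12,16-tetramethylheptadeca-3,7,11,15-tetraen-1-yl]oxiran-2-yl]methanol
Conditions: Ti(OiPr)4 (10 mol %), L-(+)-diethyl tartrate (12 mol %), t-BuOOH, 4 Å MS, CH2Cl2, −20 °C
Reagents that add atoms: tert-butyl hydroperoxide, CC(C)(C)OO
Why: Sharpless asymmetric epoxidation is confined to the allylic alcohol alkene, and L-(+)-tartrate should deliver oxygen to the face of the (E)-2-methyl-2-alken-1-ol that gives the (2S,3S)-epoxide, which fixes both future ring stereocentres.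

Step 6
Reactants: 7 the (2S,3S)-epoxy alcohol; 8 3-methylbutan-2-one
Product: 12 (3S,4S)-4-hydroxy-2,2,4-trimethyl-3-[(3E,7E,11E)-3,8,12,16-tetramethylheptadeca-3,7,11,15-tetraen-1-yl]cyclohexan-1-one, via epoxy triflate 9 (not isolated), via ketone dianion 10 (not isolated), via epoxy enolate 11 (not isolated)
Conditions: 7: n-BuLi, Et2O, −78 °C, then Tf2O; 8: KH, THF, 25 °C, then n-BuLi, TMEDA, 0 °C; triflate solution added to the dianion at −78 °C; LiClO4, −78 → 25 °C; aq. NH4Cl
Reagents that add atoms: none
Why: The cross-conjugated 2-oxidoallyl dianion 10 should be alkylated at its unhindered CH2 terminus by the primary triflate 9 (SN2, new CH2–CH2 bond), which unveils regiospecifically the tetrasubstituted enolate 11, whose carbon then opens the epoxide at the secondary carbon with inversion (new CMe2–CH bond) to give the cyclohexanone alkoxide. The closest known reaction type is the annulation of ketone α,α′-dianions with 1,3-dihalides to cyclohexanones, combined with the intramolecular, lithium-salt-assisted opening of epoxides by ketone enolates. The ring closes by a 6-endo-tet epoxide opening that is 6-enolendo with respect to the enolate. The carbinol centre is carried unchanged from the Sharpless epoxide and the adjacent CH centre is set by SN2 inversion, so the trans (S,S) relationship of hydroxyl and side chain follows from anti opening of the E-epoxide. The step needs C- over O-alkylation and attack at the secondary, not the fully substituted, epoxide carbon (6-endo over 5-exo). The dianion route delivers only the enolate that can close a six-membered ring, lithium counter-ions favour C-alkylation, the fully substituted epoxide carbon is closed to SN2 attack, and the triflate carbon has no β-hydrogen for elimination.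

Step 7
Reactants: 12 the hydroxy ketone
Product: 13 (1S,2S)-1,3,3-trimethyl-2-[(3E,7E,11E)-3,8,12,16-tetramethylheptadeca-3,7,11,15-tetraen-1-yl]cyclohexan-1-ol (target)
Conditions: N2H4·H2O, KOH, diethylene glycol, 130 °C; then 200 °C with removal of water
Reagents that add atoms: none
Why: Wolff–Kishner reduction (Huang–Minlon procedure) should convert the ring carbonyl into CH2 by way of the hydrazone anion with loss of N2; the carbonyl is flanked by a quaternary carbon and a CH2, so neither stereocentre can epimerise, and the isolated trisubstituted alkenes and the tertiary alcohol should tolerate hot KOH.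

**Compound list**

1 | (E)-geranyl bromide, (2E)-1-bromo-3,7-dimethylocta-2,6-diene | CC(C)=CCC/C(C)=C/CBr | starting material
2 | geranyl phenyl sulfone, [(2E)-3,7-dimethylocta-2,6-dien-1-yl]sulfonylbenzene | CC(C)=CCC/C(C)=C/CS(=O)(=O)c1ccccc1 | intermediate
3 | (2E,6E)-2,6-dimethyl-8-(phenylsulfonyl)octa-2,6-dien-1-ol | OC/C(C)=C/CC/C(C)=C/CS(=O)(=O)c1ccccc1 | intermediate
4 | (2E,6E)-farnesyl bromide, (2E,6E)-1-bromo-3,7,11-trimethyldodeca-2,6,10-triene | CC(C)=CCC/C(C)=C/CC/C(C)=C/CBr | starting material
5 | (2E,6E,10E,14E)-2,6,11,15,19-pentamethyl-8-(phenylsulfonyl)icosa-2,6,10,14,18-pentaen-1-ol (racemic at C8) | CC(C)=CCC/C(C)=C/CC/C(C)=C/CC(S(=O)(=O)c1ccccc1)/C=C(\C)CC/C=C(\C)CO | intermediate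
6 | (2E,6E,10E,14E)-2,6,11,15,19-pentamethylicosa-2,6,10,14,18-pentaen-1-ol | CC(C)=CCC/C(C)=C/CC/C(C)=C/CC/C=C(\C)CC/C=C(\C)CO | intermediate
7 | [(2S,3S)-2-methyl-3-[(3E,7E,11E)-3,8,12,16-tetramethylheptadeca-3,7,11,15-tetraen-1-yl]oxiran-2-yl]methanol | CC(C)=CCC/C(C)=C/CC/C(C)=C/CC/C=C(\C)CC[C@@H]1O[C@@]1(C)CO | intermediate
8 | 3-methylbutan-2-one | CC(=O)C(C)C | starting material
9 | [(2S,3S)-2-methyl-3-[(3E,7E,11E)-3,8,12,16-tetramethylheptadeca-3,7,11,15-tetraen-1-yl]oxiran-2-yl]methyl trifluoromethanesulfonate | CC(C)=CCC/C(C)=C/CC/C(C)=C/CC/C=C(\C)CC[C@@H]1O[C@@]1(C)COS(=O)(=O)C(F)(F)F | intermediate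
10 | α,α′-dianion of 3-methylbutan-2-one (2-oxidoallyl dianion, potassium lithium salt) | [Li+].[K+].[CH2-]C([O-])=C(C)C | intermediate
11 | lithium 2-methyl-5-[(2S,3S)-2-methyl-3-[(3E,7E,11E)-3,8,12,16-tetramethylheptadeca-3,7,11,15-tetraen-1-yl]oxiran-2-yl]pent-2-en-3-olate | CC(C)=CCC/C(C)=C/CC/C(C)=C/CC/C=C(\C)CC[C@@H]1O[C@@]1(C)CCC([O-])=C(C)C.[Li+] | intermediate
12 | (3S,4S)-4-hydroxy-2,2,4-trimethyl-3-[(3E,7E,11E)-3,8,12,16-tetramethylheptadeca-3,7,11,15-tetraen-1-yl]cyclohexan-1-one | CC(C)=CCC/C(C)=C/CC/C(C)=C/CC/C=C(\C)CC[C@H]1C(C)(C)C(=O)CC[C@]1(C)O | intermediate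
13 | (1S,2S)-1,3,3-trimethyl-2-[(3E,7E,11E)-3,8,12,16-tetramethylheptadeca-3,7,11,15-tetraen-1-yl]cyclohexan-1-ol | CC(C)=CCC/C(C)=C/CC/C(C)=C/CC/C=C(\C)CC[C@H]1C(C)(C)CCC[C@]1(C)O | target

Total step count: 7. Longest linear sequence: 7 steps (1 → 13).

**Steps most likely to fail**

Step 6. The enolate 11 may alkylate at oxygen and not at carbon, ring closure at the congested secondary epoxide carbon may stall, or dianion formation may be incomplete. The fallback makes the two bonds one after the other with a doubly activated donor; it sets out from 7 and comes back at 12. Epoxy alcohol 7 is converted with I2, PPh3 and imidazole into the epoxy iodide F1. The sodium enolate of ethyl 4-methyl-3-oxopentanoate (NaH, THF–DMF) is C-alkylated by F1 to give the open-chain keto ester F2. Its dianion (LiN(iPr)2, 2.2 equiv, THF, −78 → 0 °C) should close the ring through the γ-carbon by opening the epoxide at the secondary carbon, giving the cyclic β-keto ester F3. Saponification and decarboxylation (KOH, aqueous MeOH; then AcOH, 60 °C) return hydroxy ketone 12.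

Step 7. Hydrazone formation at the carbonyl next to the quaternary carbon may be slow, and prolonged heating in base may cause alkene migration or loss of the tertiary alcohol. The fallback deoxygenates by a radical route; it sets out from 12 and comes back at 13. Reduction with LiAlH4 in THF gives the diol F4. The secondary hydroxyl alone is acylated with phenyl chlorothionoformate (pyridine, DMAP, CH2Cl2) to the thionocarbonate F5. Barton–McCombie reduction (Bu3SnH, AIBN, toluene, 110 °C) gives 13.

Step 2. The allylic oxidation may stop at low conversion, run on to the enal, or attack internal allylic positions. The fallback builds the E-allylic alcohol by olefination; it sets out from 2 and comes back at 3. Epoxidation of the terminal alkene of 2 with mCPBA (CH2Cl2, 0 °C) gives the epoxide F6. Cleavage with HIO4 (aqueous THF) gives the aldehyde F7. Wittig reaction with Ph3P=C(CH3)CO2Et (CH2Cl2, 25 °C) gives the E-enoate F8, and reduction with iBu2AlH (CH2Cl2, −78 °C) gives 3.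

**Further compounds**

F1 | step 6 | (2R,3S)-2-(iodomethyl)-2-methyl-3-[(3E,7E,11E)-3,8,12,16-tetramethylheptadeca-3,7,11,15-tetraen-1-yl]oxirane | CC(C)=CCC/C(C)=C/CC/C(C)=C/CC/C=C(\C)CC[C@@H]1O[C@@]1(C)CI
F2 | step 6 | ethyl 4-methyl-2-[[(2S,3S)-2-methyl-3-[(3E,7E,11E)-3,8,12,16-tetramethylheptadeca-3,7,11,15-tetraen-1-yl]oxiran-2-yl]methyl]-3-oxopentanoate (mixture at C2) | CC(C)=CCC/C(C)=C/CC/C(C)=C/CC/C=C(\C)CC[C@@H]1O[C@@]1(C)CC(C(=O)OCC)C(=O)C(C)C
F3 | step 6 | ethyl (4S,5S)-5-hydroxy-3,3,5-trimethyl-2-oxo-4-[(3E,7E,11E)-3,8,12,16-tetramethylheptadeca-3,7,11,15-tetraen-1-yl]cyclohexane-1-carboxylate (mixture at C1) | CC(C)=CCC/C(C)=C/CC/C(C)=C/CC/C=C(\C)CC[C@H]1C(C)(C)C(=O)C(C(=O)OCC)C[C@]1(C)O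
F4 | step 7 | (1S,2S)-1,3,3-trimethyl-2-[(3E,7E,11E)-3,8,12,16-tetramethylheptadeca-3,7,11,15-tetraen-1-yl]cyclohexane-1,4-diol (mixture at C4) | CC(C)=CCC/C(C)=C/CC/C(C)=C/CC/C=C(\C)CC[C@H]1C(C)(C)C(O)CC[C@]1(C)O
F5 | step 7 | O-[(3S,4S)-4-hydroxy-2,2,4-trimethyl-3-[(3E,7E,11E)-3,8,12,16-tetramethylheptadeca-3,7,11,15-tetraen-1-yl]cyclohexyl] O-phenyl carbonothioate (mixture at C1) | CC(C)=CCC/C(C)=C/CC/C(C)=C/CC/C=C(\C)CC[C@H]1C(C)(C)C(OC(=S)Oc2ccccc2)CC[C@]1(C)O
F6 | step 2 | 3,3-dimethyl-2-[(3E)-3-methyl-5-(phenylsulfonyl)pent-3-en-1-yl]oxirane (racemic) | CC1(C)OC1CC/C(C)=C/CS(=O)(=O)c1ccccc1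
F7 | step 2 | (4E)-4-methyl-6-(phenylsulfonyl)hex-4-enal | O=CCC/C(C)=C/CS(=O)(=O)c1ccccc1
F8 | step 2 | ethyl (2E,6E)-2,6-dimethyl-8-(phenylsulfonyl)octa-2,6-dienoate | CCOC(=O)/C(C)=C/CC/C(C)=C/CS(=O)(=O)c1ccccc1
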